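**Retrosynthetic overview**
1. Target = 12-membered lactone. Ring A is the 2-methylbenzoate ring and ring B the catechol-derived ring. Chain locants: C1=C2 is the (Z)-alkene on ring B, C3 the allylic CH–OH, C4 the CH that bears n-pentyl and the lactone oxygen. The last two steps remove an allyl group from the ring B phenol and a silyl group from O-3.
2. The macrocycle is opened at the alkyl C–O bond of the lactone (C4–O): a Mitsunobu macrolactonization in which the ring A carboxylate displaces the activated C4 hydroxyl of a (3S,4R) seco acid with inversion (12-exo-tet).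
3. Enabling feature: C4 is a plain secondary carbinol flanked only by n-pentyl and C3, and the C3/C4 oxygen pair is threo, so it is the SN2-inversion product of the erythro pair that a Felkin–Anh addition delivers. The (Z)-C1=C2 bond ortho to the diaryl ether oxygen on ring B and the meta ether/carboxyl pattern on ring A fold the C4–OH back onto the acid.
4. Seco acid ⇒ Lindlar semihydrogenation of an aryl alkyne. The C2–C3 bond comes from addition of the ring B lithium acetylide to (R)-2-(triethylsilyloxy)heptanal, made from (S)-glycidol and n-BuMgBr.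
5. Aryl alkyne ⇒ Ohira–Bestmann homologation of a diaryl ether aldehyde ⇒ SNAr of methyl 5-hydroxy-2-methylbenzoate on 3-(allyloxy)-2-fluorobenzaldehyde. Rings A and B are bought as arenes; the only ring formed is the lactone, and it is formed last.

Key step: step 12

Remark on the chemistry: the target SMILES is read as (1Z,3S,4S) in the chain locants above, i.e. a Z-alkene and a threo C3/C4 pair; these locants are used throughout.

**Step 1**
Reactants: 1 (S)-glycidol
Product: 2 (R)-heptane-1,2-diol
Conditions: n-BuMgBr (2.5 equiv), CuI (10 mol%), THF, −30 to 0 °C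
Reagents that add atoms: n-butylmagnesium bromide, CCCC[Mg]Br
Why: Copper-catalysed SN2 opening of the epoxide at its CH2 terminus by the butyl Grignard reagent (the first equivalent only deprotonates the hydroxyl) builds the pentyl chain and leaves the stereocentre untouched, its descriptor changing from S to R only because the ligand priorities change.

**Step 2**
Reactants: 2 (R)-heptane-1,2-diol
Product: 3 (R)-1,2-bis(triethylsilyloxy)heptane
Conditions: Et3SiCl (2.4 equiv), imidazole, DMF, 0 °C to rt
Reagents that add atoms: chlorotriethylsilane, CC[Si](CC)(CC)Cl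
Why: Imidazole-promoted silylation of both hydroxyls is routine and does not touch the stereocentre.

**Step 3**
Reactants: 3 (R)-1,2-bis(triethylsilyloxy)heptane
Product: 4 (R)-2-(triethylsilyloxy)heptanal
Conditions: (COCl)2, DMSO, CH2Cl2, −78 to −30 °C; then Et3N, −78 to 0 °C
Reagents that add atoms: none
Why: Swern oxidation run directly on the bis-silyl ether cleaves and oxidises only the primary triethylsilyl ether (a known selective oxidative desilylation) and should give the α-silyloxy aldehyde, which is used at once to protect the α-stereocentre from epimerisation.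

**Step 4**
Reactants: 5 2-fluoro-3-hydroxybenzaldehyde
Product: 6 3-(allyloxy)-2-fluorobenzaldehyde
Conditions: allyl bromide, K2CO3, DMF, rt
Reagents that add atoms: allyl bromide, C=CCBr
Why: Williamson O-alkylation masks the ring B phenol with a group that survives carbonate, hydroxide, mild acid and Mitsunobu conditions and can be removed late under neutral conditions with zerovalent palladium.

**Step 5**
Reactants: 6 3-(allyloxy)-2-fluorobenzaldehyde; 7 methyl 5-hydroxy-2-methylbenzoate
Product: 8 methyl 5-[2-(allyloxy)-6-formylphenoxy]-2-methylbenzoate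
Conditions: K2CO3, DMF, 90 °C
Reagents that add atoms: none
Why: Nucleophilic aromatic substitution (addition–elimination) of the ring A phenoxide at the fluorine-bearing carbon, which is activated by the ortho formyl group, should form the hindered diaryl ether.

**Step 6**
Reactants: 8 methyl 5-[2-(allyloxy)-6-formylphenoxy]-2-methylbenzoate
Product: 9 methyl 5-[2-(allyloxy)-6-ethynylphenoxy]-2-methylbenzoate
Conditions: dimethyl (1-diazo-2-oxopropyl)phosphonate, K2CO3, MeOH, 0 °C to rt
Reagents that add atoms: dimethyl (1-diazo-2-oxopropyl)phosphonate, CC(=O)C(=[N+]=[N-])P(=O)(OC)OC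
Why: Seyferth–Gilbert homologation in its Ohira–Bestmann form converts the aryl aldehyde into the terminal alkyne under carbonate/methanol conditions in which the methyl ester can only exchange with itself.

**Step 7**
Reactants: 9 methyl 5-[2-(allyloxy)-6-ethynylphenoxy]-2-methylbenzoate; 4 (R)-2-(triethylsilyloxy)heptanal
Product: 11 methyl 5-{2-(allyloxy)-6-[(3S,4R)-3-hydroxy-4-(triethylsilyloxy)non-1-yn-1-yl]phenoxy}-2-methylbenzoate, via lithium acetylide 10 (not isolated)
Conditions: LiN(SiMe3)2, THF, −78 °C; then 4, −78 °C
Reagents that add atoms: none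
Why: LiN(SiMe3)2 deprotonates the alkyne without adding to the methyl ester or metalating the benzylic methyl group, and 1,2-addition of acetylide 10 to the α-silyloxy aldehyde should follow the Felkin–Anh (polar, non-chelation) model, so the new C3 stereocentre is set anti to C4, that is (3S,4R), by substrate control, the minor C3 epimer being removed by chromatography.

**Step 8**
Reactants: 11 methyl 5-{2-(allyloxy)-6-[(3S,4R)-3-hydroxy-4-(triethylsilyloxy)non-1-yn-1-yl]phenoxy}-2-methylbenzoate
Product: 12 methyl 5-{2-(allyloxy)-6-[(3S,4R)-3-(tert-butyldimethylsilyloxy)-4-(triethylsilyloxy)non-1-yn-1-yl]phenoxy}-2-methylbenzoate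
Conditions: t-BuMe2SiOTf, 2,6-lutidine, CH2Cl2, −78 to 0 °C
Reagents that add atoms: tert-butyldimethylsilyl trifluoromethanesulfonate, CC(C)(C)[Si](C)(C)OS(=O)(=O)C(F)(F)F
Why: Silyl triflate silylation of the hindered propargylic alcohol puts on O-3 a silyl group that outlasts the triethylsilyl group on O-4 and keeps C3 blocked during the key step.

**Step 9**
Reactants: 12 methyl 5-{2-(allyloxy)-6-[(3S,4R)-3-(tert-butyldimethylsilyloxy)-4-(triethylsilyloxy)non-1-yn-1-yl]phenoxy}-2-methylbenzoate
Product: 13 methyl 5-{2-(allyloxy)-6-[(1Z,3S,4R)-3-(tert-butyldimethylsilyloxy)-4-(triethylsilyloxy)non-1-en-1-yl]phenoxy}-2-methylbenzoate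
Conditions: H2 (1 atm), Pd/CaCO3 poisoned with Pb(OAc)2 (Lindlar catalyst), quinoline, EtOAc, rt
Reagents that add atoms: none
Why: Syn delivery of hydrogen on the poisoned palladium surface (Lindlar semihydrogenation) should give the (Z)-alkene, with quinoline and monitoring of the hydrogen uptake keeping the isolated allyl ether double bond and the new styrene from being reduced.

**Step 10**
Reactants: 13 methyl 5-{2-(allyloxy)-6-[(1Z,3S,4R)-3-(tert-butyldimethylsilyloxy)-4-(triethylsilyloxy)non-1-en-1-yl]phenoxy}-2-methylbenzoate
Product: 14 5-{2-(allyloxy)-6-[(1Z,3S,4R)-3-(tert-butyldimethylsilyloxy)-4-(triethylsilyloxy)non-1-en-1-yl]phenoxy}-2-methylbenzoic acid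
Conditions: LiOH·H2O, THF/MeOH/H2O, 45 °C; then 1 M HCl to pH 4, 0 °C
Reagents that add atoms: lithium hydroxide, [Li+].[OH-]
Why: Saponification (acyl–oxygen cleavage) of the ortho-methyl benzoate is run while both carbinol oxygens are still silylated, so that no alkoxide is present that could start a 1,2-silyl shift between O-3 and O-4.

**Step 11**
Reactants: 14 5-{2-(allyloxy)-6-[(1Z,3S,4R)-3-(tert-butyldimethylsilyloxy)-4-(triethylsilyloxy)non-1-en-1-yl]phenoxy}-2-methylbenzoic acid
Product: 15 5-{2-(allyloxy)-6-[(1Z,3S,4R)-3-(tert-butyldimethylsilyloxy)-4-hydroxynon-1-en-1-yl]phenoxy}-2-methylbenzoic acid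
Conditions: pyridinium p-toluenesulfonate (cat.), MeOH/CH2Cl2, 0 °C to rt
Reagents that add atoms: none
Why: Mild acid-catalysed methanolysis cleaves the less hindered triethylsilyl ether much faster than the tert-butyldimethylsilyl ether and should free only the C4 hydroxyl.

**Step 12**
Reactants: 15 5-{2-(allyloxy)-6-[(1Z,3S,4R)-3-(tert-butyldimethylsilyloxy)-4-hydroxynon-1-en-1-yl]phenoxy}-2-methylbenzoic acid
Product: 17 O-allyl O-3-silyl macrolactone [(1Z,3S,4S); 12-membered ring closed between the ring A carboxyl oxygen and C4], via alkoxyphosphonium carboxylate 16 (not isolated)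
Conditions: PPh3 (6 equiv), DIAD (6 equiv), toluene, 2 mM, slow addition of 15 over 8 h, 0 °C to rt
Reagents that add atoms: none
Why: The PPh3/DIAD betaine deprotonates the ring A carboxylic acid and converts the only free hydroxyl, the C4–OH, into alkoxyphosphonium ion 16, whose C4 is attacked from the rear by the internal carboxylate oxygen with loss of Ph3P=O, so the ester alkyl C–O bond and the macrocycle form in the same SN2 event. The closest known reaction type is the Mitsunobu macrolactonization of hydroxy benzoic acids at secondary carbinol centres, as used for benzannulated macrolides, and the ring is closed in the 12-exo-tet mode. The C4 stereocentre is set by stereospecific Walden inversion of the (4R)-alcohol to the (4S)-ester, which turns the erythro C3/C4 pair of the Felkin–Anh adduct into the threo pair of the target, while the (3S) centre and the Z-alkene are not touched. Chemoselectivity is secured because O-3 (silyl ether) and the ring B phenol (allyl ether) are masked, because the allylic C3 oxygen is never activated and so cannot ionise or react in an SN2' sense, and because the alkyl–oxygen mode avoids acyl activation of the ortho-methyl-hindered acid. Cyclisation over oligomerisation is favoured by high dilution with slow addition and by the turn that the (Z)-C1=C2 bond ortho to the diaryl ether oxygen on ring B and the meta ether/carboxyl pattern on ring A impose on the chain. The pathways to be suppressed are E2 elimination of the alkoxyphosphonium ion and esterification through an acyloxyphosphonium ion with retention, both disfavoured by the acidity of the benzoic acid (fast protonation of the betaine) and by the low temperature.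

**Step 13**
Reactants: 17 O-allyl O-3-silyl macrolactone
Product: 18 O-3-silyl macrolactone with free ring B phenol [(1Z,3S,4S)]
Conditions: Pd(PPh3)4 (5 mol%), morpholine, THF, rt
Reagents that add atoms: none
Why: Zerovalent palladium ionises the aryl allyl ether to a π-allyl complex that is trapped by morpholine (Tsuji–Trost deallylation), under conditions neutral enough to leave the lactone, the silyl ether and the Z-alkene alone, and the ring ester cannot ionise because its alkyl carbon is not allylic.

**Step 14**
Reactants: 18 O-3-silyl macrolactone with free ring B phenol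
Product: 19 target macrolactone CNP0319567.1 [(1Z,3S,4S)]
Conditions: HF·pyridine, pyridine, THF, 0 °C to rt
Reagents that add atoms: none
Why: Fluoride cleavage of the secondary silyl ether under buffered, weakly acidic conditions should free the C3 hydroxyl without the base-induced 1,2-acyl shift that would contract the lactone and without ionising the allylic alcohol.

**Compound list**
1 | (S)-glycidol [(S)-oxiran-2-ylmethanol] | C1[C@@H](O1)CO | starting material
2 | (R)-heptane-1,2-diol | CCCCC[C@@H](O)CO | intermediate
3 | (R)-1,2-bis(triethylsilyloxy)heptane | CCCCC[C@@H](O[Si](CC)(CC)CC)CO[Si](CC)(CC)CC | intermediate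
4 | (R)-2-(triethylsilyloxy)heptanal | CCCCC[C@@H](O[Si](CC)(CC)CC)C=O | intermediate
5 | 2-fluoro-3-hydroxybenzaldehyde | O=Cc1cccc(O)c1F | starting material
6 | 3-(allyloxy)-2-fluorobenzaldehyde | O=Cc1cccc(OCC=C)c1F | intermediate
7 | methyl 5-hydroxy-2-methylbenzoate | COC(=O)c1cc(O)ccc1C | starting material
8 | methyl 5-[2-(allyloxy)-6-formylphenoxy]-2-methylbenzoate | COC(=O)c1cc(Oc2c(C=O)cccc2OCC=C)ccc1C | intermediate
9 | methyl 5-[2-(allyloxy)-6-ethynylphenoxy]-2-methylbenzoate | COC(=O)c1cc(Oc2c(C#C)cccc2OCC=C)ccc1C | intermediate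
10 | lithium acetylide of 9 (not isolated) | COC(=O)c1cc(Oc2c(C#C[Li])cccc2OCC=C)ccc1C | intermediate
11 | methyl 5-{2-(allyloxy)-6-[(3S,4R)-3-hydroxy-4-(triethylsilyloxy)non-1-yn-1-yl]phenoxy}-2-methylbenzoate | CCCCC[C@@H](O[Si](CC)(CC)CC)[C@@H](O)C#Cc1cccc(OCC=C)c1Oc1ccc(C)c(C(=O)OC)c1 | intermediate
12 | methyl 5-{2-(allyloxy)-6-[(3S,4R)-3-(tert-butyldimethylsilyloxy)-4-(triethylsilyloxy)non-1-yn-1-yl]phenoxy}-2-methylbenzoate | CCCCC[C@@H](O[Si](CC)(CC)CC)[C@@H](O[Si](C)(C)C(C)(C)C)C#Cc1cccc(OCC=C)c1Oc1ccc(C)c(C(=O)OC)c1 | intermediate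
13 | methyl 5-{2-(allyloxy)-6-[(1Z,3S,4R)-3-(tert-butyldimethylsilyloxy)-4-(triethylsilyloxy)non-1-en-1-yl]phenoxy}-2-methylbenzoate | CCCCC[C@@H](O[Si](CC)(CC)CC)[C@@H](O[Si](C)(C)C(C)(C)C)/C=C\c1cccc(OCC=C)c1Oc1ccc(C)c(C(=O)OC)c1 | intermediate
14 | 5-{2-(allyloxy)-6-[(1Z,3S,4R)-3-(tert-butyldimethylsilyloxy)-4-(triethylsilyloxy)non-1-en-1-yl]phenoxy}-2-methylbenzoic acid | CCCCC[C@@H](O[Si](CC)(CC)CC)[C@@H](O[Si](C)(C)C(C)(C)C)/C=C\c1cccc(OCC=C)c1Oc1ccc(C)c(C(=O)O)c1 | intermediate
15 | 5-{2-(allyloxy)-6-[(1Z,3S,4R)-3-(tert-butyldimethylsilyloxy)-4-hydroxynon-1-en-1-yl]phenoxy}-2-methylbenzoic acid (seco acid) | CCCCC[C@@H](O)[C@@H](O[Si](C)(C)C(C)(C)C)/C=C\c1cccc(OCC=C)c1Oc1ccc(C)c(C(=O)O)c1 | intermediate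
16 | C4 alkoxy(triphenyl)phosphonium carboxylate zwitterion of 15 (not isolated) | CCCCC[C@@H](O[P+](c1ccccc1)(c1ccccc1)c1ccccc1)[C@@H](O[Si](C)(C)C(C)(C)C)/C=C\c1cccc(OCC=C)c1Oc1ccc(C)c(C(=O)[O-])c1 | intermediate
17 | O-allyl O-3-(tert-butyldimethylsilyl) macrolactone, (1Z,3S,4S) | CCCCC[C@@H]1OC(=O)c2cc(ccc2C)Oc2c(OCC=C)cccc2/C=C\[C@@H]1O[Si](C)(C)C(C)(C)C | intermediate
18 | O-3-(tert-butyldimethylsilyl) macrolactone with free ring B phenol, (1Z,3S,4S) | CCCCC[C@@H]1OC(=O)c2cc(ccc2C)Oc2c(O)cccc2/C=C\[C@@H]1O[Si](C)(C)C(C)(C)C | intermediate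
19 | CNP0319567.1, (1Z,3S,4S) macrolactone | CCCCC[C@@H]1OC(=O)c2cc(ccc2C)Oc2c(O)cccc2/C=C\[C@@H]1O | target

**Step count and risks**
Total steps: 14. Longest linear sequence: 11 steps (steps 4 to 14 from 5; the aldehyde branch, steps 1 to 3 and then 7 to 14, is equally long).

Most likely to fail, in this order:

Step 12. SN2 at C4 is slowed by the neighbouring silyloxy-bearing carbon and by the strain of the forming ring. The alkoxyphosphonium ion may therefore eliminate, be captured intermolecularly to give oligomers, or the ester may form through an acyloxyphosphonium ion with retention. The fallback sets out from 15 and moves the ring closure to the acyl C–O bond. An intermolecular Mitsunobu inversion with 4-nitrobenzoic acid (PPh3, DIAD, THF) should give the (4S)-4-nitrobenzoate acid F1. Brief methanolysis (K2CO3, MeOH, 0 °C, kept short to avoid silyl migration) should give the threo (3S,4S)-hydroxy acid F2. Shiina macrolactonization of F2 (2-methyl-6-nitrobenzoic anhydride, DMAP, toluene, high dilution) proceeds with retention at C4 and rejoins the route at 17.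

Step 7. The Felkin–Anh bias of the α-silyloxy aldehyde may give poor facial selectivity, and the aldehyde may partly epimerise before it is consumed. The fallback sets out from 11 obtained as a C3-epimer mixture. Oxidation (Dess–Martin periodinane, NaHCO3, CH2Cl2) should give the ynone F3. Asymmetric transfer hydrogenation under reagent control (RuCl[(R,R)-TsDPEN](p-cymene), iPrOH, rt) should then reset C3 to (3S) and return to diastereomerically pure 11.

Step 9. The alkyne is flanked by an ortho-disubstituted arene and a bis-silyloxy chain, so hydrogenation may be slow enough for the allyl ether to be reduced or isomerised, or for the styrene to be over-reduced or isomerised to E. The fallback sets out from 11 and replaces catalytic hydrogenation by electron-transfer reduction before silylation. Zinc dust activated with Cu(OAc)2 and AgNO3 in MeOH/H2O reduces aryl-conjugated propargylic alcohols to Z-alkenes and is inert to isolated alkenes, and should give the (Z)-allylic alcohol F4. Silylation (t-BuMe2SiOTf, 2,6-lutidine) then rejoins the route at 13.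

**Further compounds**
F1 | step 12 | 5-{2-(allyloxy)-6-[(1Z,3S,4S)-3-(tert-butyldimethylsilyloxy)-4-(4-nitrobenzoyloxy)non-1-en-1-yl]phenoxy}-2-methylbenzoic acid | CCCCC[C@H](OC(=O)c1ccc(cc1)[N+](=O)[O-])[C@@H](O[Si](C)(C)C(C)(C)C)/C=C\c1cccc(OCC=C)c1Oc1ccc(C)c(C(=O)O)c1
F2 | step 12 | 5-{2-(allyloxy)-6-[(1Z,3S,4S)-3-(tert-butyldimethylsilyloxy)-4-hydroxynon-1-en-1-yl]phenoxy}-2-methylbenzoic acid | CCCCC[C@H](O)[C@@H](O[Si](C)(C)C(C)(C)C)/C=C\c1cccc(OCC=C)c1Oc1ccc(C)c(C(=O)O)c1
F3 | step 7 | methyl 5-{2-(allyloxy)-6-[(4R)-3-oxo-4-(triethylsilyloxy)non-1-yn-1-yl]phenoxy}-2-methylbenzoate | CCCCC[C@@H](O[Si](CC)(CC)CC)C(=O)C#Cc1cccc(OCC=C)c1Oc1ccc(C)c(C(=O)OC)c1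
F4 | step 9 | methyl 5-{2-(allyloxy)-6-[(1Z,3S,4R)-3-hydroxy-4-(triethylsilyloxy)non-1-en-1-yl]phenoxy}-2-methylbenzoate | CCCCC[C@@H](O[Si](CC)(CC)CC)[C@@H](O)/C=C\c1cccc(OCC=C)c1Oc1ccc(C)c(C(=O)OC)c1
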